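Take the smaller J charge of the two runs, 1 equiv against 1.5 equiv, and ask what stands in the north flask at 4.0 h.

| flask | D | J | remark | time |
|---|---|---|---|---|
| north | 0.44 M | 1 equiv | the very flask that is asked about, followed so far |  |
| north-west | 0.44 M | 1.5 equiv | run made earlier |  |
| flask | 0.44 M | 1.00 equiv |  | 4.0 h |

| run | time / min | D / % | G / % |
|---|---|---|---|
| north | 4.00 | 76 | 0 |
| north | 12.0 | 55 | 2 |
| north | 20.0 | 45 | 6 |
| north | 30.0 | 36 | 7 |
| north | 50.0 | 23 | 5 |
| north-west | 8.00 | 65 | 2 |
| north-west | 25.0 | 38 | 7 |
| north-west | 40.0 | 30 | 7 |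
| north-west | 60.0 | 21 | 9 |
| north-west | 90.0 | 15 | 7 |

(readings scatter by 1.5 percentage points)

* part of the D gone at 4.0 h
* the G standing at 4.0 h, as a percentage of the D charged

- percent here means D units held: one X or Z counts as two
- what may be going on: D + J <-> L; L <-> G + Q; 2 D -> X; 2 D -> Z

Write the balance of J. What J has lost sits in L or G, and each G brings one Q, so, taking L as small, J left is the charge less G. Define W, the reaction quotient, as G squared over D times J left, all as fractions of the D charged; the last north-west reading gives 0.0228, up from 0.00902 at 25.0 min. Treat it as a low value for the north flask too, and as a reading with its scatter.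

Now bound G. In the north run, 1/D climbs 0.0659 min⁻¹; carry that line on and D reaches 5.93 %, so conversion is near 94.1 %. L and G hold D that may come back, so call this the low side of D.

Low W and low D put my estimated floor of G at 3.55 %. For a rough roof, take the top north reading, 7 %, scatter included.

The forecast says conversion 93 % and G 3.3 %, this G just under that floor, from a G that “then sags, which suggests equilibrium”.

The flask gives conversion 92.5 % and G 5.71 %.

    D + J ⇌ L (K = 0.190 M⁻¹, k = 8.00 × 10⁻⁴ M⁻¹ s⁻¹)
    L ⇌ G + Q (K = 0.180 M, k = 8.80 × 10⁻⁴ s⁻¹)
    2 D → X (k = 0.00110 M⁻¹ s⁻¹)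
    2 D → Z (k = 7.00 × 10⁻⁷ M⁻¹ s⁻¹)

In that flask less of the D is left, 7.5 %, than of the J, 94 %. Put both into W: G comes to 4.02 %, under the flask's G.

Read the same flask at 1.5 h. The line gives D 14.3 %, and W puts the estimated floor at 5.52 %. Computed, D is 15.4 % and G 7.00 %, above that floor.

(The readings are simulated for substances that don't exist; scatter was added.)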